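From the constants of this catalyst we read one ratio off the runs, and we carry that ratio through the flasks below.

the same everywhere: free catalyst 0.1 mol%

| flask | substrate | partner | remark | time |
|---|---|---|---|---|
| winter | 0.18 M | 1 equiv | run made earlier |  |
| autumn | 0.18 M | 0.67 equiv | run made earlier |  |
| midnight | 0.18 M | 1.5 equiv | run made earlier |  |
| delta | 0.18 M | 1.00 equiv (fed, over 5.0 min) | all else is in the flask from the start; the feed brings no volume worth counting | 8.0 min |
| eta | 0.18 M | 1.00 equiv | everything together at the start | 8.0 min |
| beta | 0.18 M (fed, over 5.0 min) | 1.00 equiv | all else is in the flask from the start; the feed brings no volume worth counting | 8.0 min |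

- winter (time / min: target / %): 0.250: 22; 0.667: 40; 1.33: 54; 2.00: 57; 3.00: 69; 4.00: 67; 5.00: 67
- autumn (time / min: target / %): 0.833: 35; 1.33: 37; 2.00: 43; 2.50: 44; 4.00: 44; 6.00: 48; 10.0: 45
- midnight (time / min: target / %): 1.33: 71; 3.00: 81; 4.00: 86; 6.00: 86; 8.00: 85; 10.0: 85

(each reading ± 2 percentage points)

1. the best flask by amount of target, in percent of the substrate charged; "all alike" if 1.5 percentage points covers them all (delta / eta / beta / all alike)
2. amount of target at the end, in percent of the substrate charged, delta
3. amount of target at the end, in percent of the substrate charged, eta
4. amount of target at the end, in percent of the substrate charged, beta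

- the earlier runs were read with a standard deviation of 2 percentage points
- on the list of suspects stand: substrate + catalyst intermediate A <-> catalyst intermediate B; partner + free catalyst <-> catalyst intermediate A; catalyst intermediate B -> free catalyst + target; catalyst intermediate B -> spent catalyst A; partner -> decomposed reagent; catalyst intermediate A + target -> spent catalyst B

We keep the books on partner, the limiting reagent, since the plateau as read climbs with its charge: 45.2% in autumn, 67.7% in winter and 85.5% at midnight. In the winter run the catalyst forms can hold hardly any of the partner, being charged at 0.1 mol%. In winter target takes 67.7% of the partner charge, which on our books leaves 32.3% for decomposed reagent and 32.3% of the substrate unused. We take decomposition to be first-order in partner and the target route to go with c(partner) times c(substrate), so at this loading the share of partner reaching target is c(substrate)/(c(substrate) + c(even)), with c(even) a constant that we now read from the runs. Replacing the falling curve by its logarithmic mean, 0.108 M in winter, gives 0.0515 M. Autumn gives 0.0650 M and midnight 0.0601 M. Their mean, a reading with the scatter of the runs, is 0.0589 M, which we call c(even), the substrate level at which partner splits evenly between target and decomposition.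

Our own reckoning puts eta at the winter plateau, 67.7%. For delta we let substrate fall straight from charge to remainder, a mean of 0.119 M and so 66.9%. For beta we guess a mean of 0.0450 M, which gives 43.3%. Our delta and eta then lie 0.80 percentage points apart, inside the margin of 1.5 points, so we call those two alike and put beta below both. The forecast says 65.5% for delta, 67% for eta and 35% for beta, with eta best, holding that “Selectivity then depends only on substrate level”. On beta the forecast stands below our reckoning.

The flasks give 68.5% for delta, 65.5% for eta and 38.5% for beta, so delta is best. Over the first 5.0 min, delta held a mean substrate of 0.131 M, and with c(even) that gives a share of 69.0%. The mean of 0.0462 M over the same minutes in beta gives 44.0%, which stands 5.5 points above the result of beta, and that gap is the error of replacing the curve by its mean there.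

    substrate + catalyst intermediate A ⇌ catalyst intermediate B (K = 26.0 L mol⁻¹, k = 300 L mol⁻¹ s⁻¹)
    partner + free catalyst ⇌ catalyst intermediate A (K = 12.0 L mol⁻¹, k = 150 L mol⁻¹ s⁻¹)
    catalyst intermediate B → free catalyst + target (k = 300 s⁻¹)
    catalyst intermediate B → spent catalyst A (k = 0.0620 s⁻¹)
    partner → decomposed reagent (k = 0.00730 s⁻¹)
    catalyst intermediate A + target → spent catalyst B (k = 0.0280 L mol⁻¹ s⁻¹)

Take delta at 0.4 mol% of free catalyst, assuming c(even) falls in step with loading to 0.0147 M. Lending it delta's mean gives 89.9%, and the computed flask gives 89.5%.

(All runs come from a simulation with made-up constants, noise included.)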